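Ring A and its γ-lactone are forged together by contracting a seven-membered ring. In the α-bromo ketone precursor C10 is still bonded to the carbonyl carbon C6; the C19 alkoxide on C4 adds to C6 and C10 shifts from C6 to C5 with loss of bromide (intramolecular quasi-Favorskii contraction). This exploits the 1,4-relationship of O19 and C6 and the place of C5 between C6 and quaternary C4, and gives the cis-fused C4/C5 bicycle with an exocyclic methylene on C10. The bicycle then steers a Ti(III) epoxide–acrylate spirolactonisation that sets C10 and joins a limonene-derived C7–C17 fragment; a SmI2 ketyl–olefin cyclisation and a lactone-enolate aldol close rings C and D.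

Key step: step 5

Remark: atoms carry ent-kaurane numbers (ring A = C1–C5 + C10; γ-lactone C4–C19–O–C6–C5; δ-lactone C10–C20–O–C7–C8–C9; ring C = C8, C9, C11–C14; ring D = C8, C14, C13, C16, C15).
Assumption: 3-methylcyclohept-2-en-1-one and (S)-(−)-limonene are taken as purchasable; centres left open in a SMILES string are epimer mixtures that do not matter.

**Route**

Step 1
Reactants: 1 3-methylcyclohept-2-en-1-one
Product: 2 (R)-3-[(E)-hex-1-en-1-yl]-3-methylcycloheptan-1-one
Conditions: hex-1-yne, DIBAL-H, heptane, 55 °C; then 1, CuTC (5 mol %), chiral phosphinamine ligand (SimplePhos type, enantiomer that gives the R ketone), Et2O, −30 °C; aq. HCl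
Reagents that add atoms: hex-1-yne C#CCCCC
Why: Cu-catalysed asymmetric conjugate addition of a hydroalumination-derived alkenylalane to a β-methyl cyclic enone should give the β-quaternary ketone, the chiral Cu complex choosing the enone face and so setting C4, with the alkenyl group serving as a masked C19 hydroxymethyl.

Step 2
Reactants: 2 (R)-3-[(E)-hex-1-en-1-yl]-3-methylcycloheptan-1-one
Product: 5 (6R)-6-[(E)-hex-1-en-1-yl]-6-methyl-2-methylidenecycloheptan-1-one, via Mannich base 3 (not isolated), via methiodide of the Mannich base 4 (not isolated)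
Conditions: LDA, THF, −78 °C; Me2N+=CH2 I−; then MeI; aq. NaHCO3
Reagents that add atoms: dimethyl(methylidene)ammonium iodide C=[N+](C)C.[I-]
Why: kinetic deprotonation should occur at the unhindered C10 methylene and not at the neopentyl C5, and Mannich reaction followed by quaternisation and E1cB elimination gives the exocyclic enone without a new stereocentre.

Step 3
Reactants: 5 (6R)-6-[(E)-hex-1-en-1-yl]-6-methyl-2-methylidenecycloheptan-1-one
Product: 7 (6R)-6-(hydroxymethyl)-6-methyl-2-methylidenecycloheptan-1-one, via keto aldehyde 6 (not isolated)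
Conditions: O3 (1 equiv, Sudan Red 7B end point), CH2Cl2, −78 °C; Me2S; then NaBH(OAc)3, AcOH, 0 °C → rt
Reagents that add atoms: ozone [O-][O+]=O
Why: ozonolysis should cleave the electron-rich disubstituted alkene well before the electron-poor enone C=C, and triacetoxyborohydride reduces the aldehyde but not the ketone (chemoselective reduction), leaving C4 untouched.

Step 4
Reactants: 7 (6R)-6-(hydroxymethyl)-6-methyl-2-methylidenecycloheptan-1-one
Product: 9 (3S)-2-bromo-3-(hydroxymethyl)-3-methyl-7-methylidenecycloheptan-1-one (C2 epimers), via bis(trimethylsilyl) dienol ether 8 (not isolated)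
Conditions: LiHMDS (2.2 equiv), TMSCl, THF, −78 °C; then NBS, −78 °C; aq. citric acid
Reagents that add atoms: N-bromosuccinimide O=C1CCC(=O)N1Br
Why: with C10 sp2 and C4 quaternary the ketone can enolise only toward C5, so the silyl dienol ether forms regiospecifically and NBS brominates its C5 terminus (α-bromination through a silyl enol ether), the C5 epimer ratio being irrelevant for step 5 and the C4 centre unchanged.

Step 5
Reactants: 9 (3S)-2-bromo-3-(hydroxymethyl)-3-methyl-7-methylidenecycloheptan-1-one
Product: 11 (3aR,7aS)-3a-methyl-7-methylidenehexahydro-2-benzofuran-1(3H)-one, via potassium hemiketal alkoxide 10 (not isolated)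
Conditions: KOt-Bu (1.0 equiv), t-BuOH–THF (0.02 M), 0 °C → rt; AcOH quench
Reagents that add atoms: none
Why: Intramolecular quasi-Favorskii (semibenzilic) contraction: the C19 alkoxide adds to the C6 ketone to give bridged hemiketal alkoxide 10, and in the epimer with bromine cis to C19 the C6–C10 bond is antiperiplanar to C5–Br, so the oxyanion pushes the vinylic C10 from C6 to C5 as bromide leaves and the hemiketal carbon becomes the lactone carbonyl. The closest known reaction is the quasi-Favorskii contraction of α-halo ketones without enolisable α'-hydrogens on alkoxide addition, together with the 1,2-aryl shift of α-halo ketals. The γ-lactone closes by 5-exo-trig hemiketalisation, and ring A arises by a three-centre 1,2-shift that contracts the seven-membered carbocycle to six. C5 is set by inversion at the C–Br carbon, and because C10 can reach C5 only from the side of its own bridge the junction should be cis (H5 syn to the C4 methyl), with C4 untouched. The unreactive C5 epimer equilibrates through the bromo enolate, so both epimers should funnel into one product. A cyclopropanone pathway and elimination are excluded because C10 is sp2 and C4 quaternary, and epoxy-ether formation would require a strained oxirane at the bridgehead of the hemiketal.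

Step 6
Reactants: 11 (3aR,7aS)-3a-methyl-7-methylidenehexahydro-2-benzofuran-1(3H)-one
Product: 12 C10/C20 spiro-epoxide of 11 (both C10 epimers)
Conditions: mCPBA, NaHCO3, CH2Cl2, 0 °C
Reagents that add atoms: mCPBA OOC(=O)c1cccc(Cl)c1
Why: peracid (Prilezhaev) epoxidation of the only alkene, the new spiro centre being irrelevant because it becomes a planar radical in step 12.

Step 7
Reactants: 13 (S)-(−)-limonene
Product: 15 (3S)-6-oxo-3-(prop-1-en-2-yl)heptanal, via limonene 1,2-oxide 14 (not isolated)
Conditions: mCPBA (1.0 equiv), CH2Cl2, 0 °C; then H5IO6, THF–H2O, rt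
Reagents that add atoms: mCPBA OOC(=O)c1cccc(Cl)c1; water O
Why: the peracid should epoxidise the more electron-rich trisubstituted ring alkene, and periodic acid hydrolyses and cleaves either epoxide diastereomer (glycol cleavage) to one keto aldehyde in which the limonene stereocentre has become C13.

Step 8
Reactants: 15 (3S)-6-oxo-3-(prop-1-en-2-yl)heptanal
Product: 16 (5S)-7,7-dimethoxy-5-(prop-1-en-2-yl)heptan-2-one
Conditions: HC(OMe)3, MeOH, CeCl3·7H2O (cat.), rt
Reagents that add atoms: trimethyl orthoformate COC(OC)OC
Why: Ce(III)-catalysed acetalisation should take the aldehyde selectively over the methyl ketone and touches no stereocentre.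

Step 9
Reactants: 16 (5S)-7,7-dimethoxy-5-(prop-1-en-2-yl)heptan-2-one
Product: 17 (4S)-6,6-dimethoxy-4-(prop-1-en-2-yl)hexanoic acid
Conditions: NaOBr (from Br2, aq. NaOH), 1,4-dioxane, 0 °C; then NaH2PO4 (pH 4)
Reagents that add atoms: sodium hydroxide [Na+].[OH-]
Why: haloform reaction: cold alkaline hypobromite tribrominates the methyl group and hydroxide cleaves the CBr3 ketone to the carboxylate (C1 becomes C7), acetal and isolated alkene being stable to these basic conditions.

Step 10
Reactants: 17 (4S)-6,6-dimethoxy-4-(prop-1-en-2-yl)hexanoic acid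
Product: 18 methyl (4S)-6,6-dimethoxy-4-(prop-1-en-2-yl)hexanoate
Conditions: MeI, K2CO3, DMF, rt
Reagents that add atoms: iodomethane CI
Why: SN2 O-alkylation of the carboxylate under non-acidic conditions that keep the acetal.

Step 11
Reactants: 18 methyl (4S)-6,6-dimethoxy-4-(prop-1-en-2-yl)hexanoate
Product: 21 methyl (4S)-6,6-dimethoxy-2-methylidene-4-(prop-1-en-2-yl)hexanoate, via amino ester 19 (not isolated), via methiodide of the amino ester 20 (not isolated)
Conditions: LDA, THF, −78 °C; Me2N+=CH2 I−; then MeI, MeOH; aq. NaHCO3
Reagents that add atoms: dimethyl(methylidene)ammonium iodide C=[N+](C)C.[I-]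
Why: ester-enolate Mannich reaction followed by quaternisation and E1cB elimination gives the 2-substituted acrylate (C8=C9), with C13 remote and unaffected.

Step 12
Reactants: 12 C10/C20 spiro-epoxide of 11; 21 methyl (4S)-6,6-dimethoxy-2-methylidene-4-(prop-1-en-2-yl)hexanoate
Product: 23 spiro bis-lactone acetal (C8 epimers), via hydroxy ester 22 (not isolated)
Conditions: Cp2TiCl2 (20 mol %), Zn, 2,4,6-collidine·HCl, THF, rt; then DBU (cat.), PhMe, 60 °C
Reagents that add atoms: none
Why: Ti(III) reductive epoxide opening gives the tertiary C10 radical, which should add (Giese) to acrylate 21 from the face anti to the axial C19 methylene of the cis-fused lactone, so both epoxide epimers converge on C10 with C9 cis to the C4 methyl and C20–O cis to C19, after which base closes the δ-lactone C10–C20–O–C7(=O)–C8–C9 and keeps C5 in its cis-fused arrangement.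

Step 13
Reactants: 23 spiro bis-lactone acetal
Product: 25 C8=C9 unsaturated spiro bis-lactone acetal, via C8 phenylselenide 24 (not isolated)
Conditions: LiHMDS, THF, −78 °C; PhSeBr; then 30% H2O2, pyridine, CH2Cl2, 0 °C
Reagents that add atoms: none
Why: LiHMDS should enolise the δ-lactone at C8 and not the γ-lactone at C5 (shielded by two quaternary neighbours), and selenoxide syn-elimination toward the ring C9–H gives the endocyclic unsaturated lactone, as 2-alkyl-2-selenocyclohexanones do, erasing the C8 centre.

Step 14
Reactants: 25 C8=C9 unsaturated spiro bis-lactone acetal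
Product: 26 C11 aldehyde of the unsaturated spiro bis-lactone
Conditions: PPTS, acetone–H2O, 50 °C
Reagents that add atoms: water O
Why: mild acid hydrolysis of the dimethyl acetal, to which lactones and alkenes are inert.

Step 15
Reactants: 26 C11 aldehyde of the unsaturated spiro bis-lactone
Product: 27 tetracyclic 11-alcohol (ring C closed by C9–C11; C8 epimers)
Conditions: SmI2 (2.5 equiv), t-BuOH (2 equiv), THF, −78 → −20 °C
Reagents that add atoms: none
Why: SmI2 ketyl–olefin cyclisation in which the C11 ketyl adds 6-endo to the β-carbon C9 of the unsaturated lactone on the face anti to C5 of spiro ring A, through a chair that has C10 and the C13 isopropenyl group equatorial and the samarium-bound oxygen axial beside the developing enolate (chelation to the lactone carbonyl), which sets C9 and C11 before the samarium enolate is protonated at C8.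

Step 16
Reactants: 27 tetracyclic 11-alcohol
Product: 29 tetracyclic enal (C13 carries 3-oxoprop-1-en-2-yl), via C15 allylic alcohol 28 (not isolated)
Conditions: SeO2 (0.5 equiv), t-BuOOH, CH2Cl2, rt; filter; then MnO2, CH2Cl2, rt
Reagents that add atoms: selenium dioxide O=[Se]=O; tert-butyl hydroperoxide CC(C)(C)OO
Why: SeO2 allylic oxidation (ene reaction, then [2,3]-shift) should take the isopropenyl methyl group in preference to the tertiary C13–H, as it does in isopropenyl terpenes, and MnO2 carries the allylic alcohol on to the 2-substituted acrolein (the aldehyde carbon is C15) without touching the saturated C11 alcohol or any stereocentre.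

Step 17
Reactants: 29 tetracyclic enal
Product: 30 15-deoxo-15-hydroxyludongnin A (C15 epimers)
Conditions: LiHMDS (2.2 equiv), THF, −78 °C; AcOH quench at −78 °C
Reagents that add atoms: none
Why: intramolecular aldol addition in which the C8 lithium enolate of the δ-lactone adds to the non-enolisable C15 aldehyde (5-exo-trig) from the chair of ring C that carries the C13 acrolein arm axial, so the C8–C15 bond can form only on the face of C8 syn to C13, which fixes the quaternary C8 centre, while the C15 carbinol configuration is irrelevant and the cold acidic quench forestalls retro-aldol cleavage.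

Step 18
Reactants: 30 15-deoxo-15-hydroxyludongnin A
Product: 31 ludongnin A
Conditions: MnO2, CH2Cl2, rt
Reagents that add atoms: none
Why: MnO2 oxidises allylic alcohols selectively, so the C15 carbinol should give the α-methylene ketone while the saturated C11 alcohol and all stereocentres stay untouched.

**Compound list**

1 | 3-methylcyclohept-2-en-1-one | CC1=CC(=O)CCCC1 | starting material
2 | (R)-3-[(E)-hex-1-en-1-yl]-3-methylcycloheptan-1-one | O=C1CCCC[C@@](C)(/C=C/CCCC)C1 | intermediate
3 | Mannich base: (6R)-2-[(dimethylamino)methyl]-6-[(E)-hex-1-en-1-yl]-6-methylcycloheptan-1-one (C2 epimers) | CN(C)CC1CCC[C@@](C)(/C=C/CCCC)CC1=O | intermediate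
4 | methiodide of the Mannich base (trimethylammonium iodide of 3) | C[N+](C)(C)CC1CCC[C@@](C)(/C=C/CCCC)CC1=O.[I-] | intermediate
5 | (6R)-6-[(E)-hex-1-en-1-yl]-6-methyl-2-methylidenecycloheptan-1-one | C=C1CCC[C@@](C)(/C=C/CCCC)CC1=O | intermediate
6 | keto aldehyde: (1R)-1-methyl-4-methylidene-3-oxocycloheptane-1-carbaldehyde | C=C1CCC[C@@](C)(C=O)CC1=O | intermediate
7 | (6R)-6-(hydroxymethyl)-6-methyl-2-methylidenecycloheptan-1-one | C=C1CCC[C@@](C)(CO)CC1=O | intermediate
8 | bis(trimethylsilyl) dienol ether of 7 (O-TMS on C19, 2-silyloxy-1,3-diene C5=C6–C10=C20) | C=C1CCC[C@@](C)(CO[Si](C)(C)C)C=C1O[Si](C)(C)C | intermediate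
9 | (3S)-2-bromo-3-(hydroxymethyl)-3-methyl-7-methylidenecycloheptan-1-one (C2 epimers) | C=C1CCC[C@@](C)(CO)C(Br)C1=O | intermediate
10 | potassium hemiketal alkoxide: potassium salt of the bridged C19–O–C6 hemiketal of 9 | C=C1CCC[C@@]2(C)COC1([O-])C2Br.[K+] | intermediate
11 | (3aR,7aS)-3a-methyl-7-methylidenehexahydro-2-benzofuran-1(3H)-one (cis-fused; C3a = C4, C7a = C5, C7 = C10) | C=C1CCC[C@@]2(C)COC(=O)[C@H]21 | intermediate
12 | C10/C20 spiro-epoxide of 11 (both C10 epimers) | O1CC12CCC[C@@]3(C)COC(=O)[C@H]32 | intermediate
13 | (S)-(−)-limonene | CC1=CC[C@H](CC1)C(C)=C | starting material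
14 | (4S)-limonene 1,2-oxide (cis/trans) | CC12OC1C[C@H](CC2)C(C)=C | intermediate
15 | (3S)-6-oxo-3-(prop-1-en-2-yl)heptanal | CC(=O)CC[C@H](C(C)=C)CC=O | intermediate
16 | (5S)-7,7-dimethoxy-5-(prop-1-en-2-yl)heptan-2-one | CC(=O)CC[C@H](C(C)=C)CC(OC)OC | intermediate
17 | (4S)-6,6-dimethoxy-4-(prop-1-en-2-yl)hexanoic acid | OC(=O)CC[C@H](C(C)=C)CC(OC)OC | intermediate
18 | methyl (4S)-6,6-dimethoxy-4-(prop-1-en-2-yl)hexanoate | COC(=O)CC[C@H](C(C)=C)CC(OC)OC | intermediate
19 | amino ester: methyl (4S)-2-[(dimethylamino)methyl]-6,6-dimethoxy-4-(prop-1-en-2-yl)hexanoate (C2 epimers) | COC(=O)C(CN(C)C)C[C@H](C(C)=C)CC(OC)OC | intermediate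
20 | methiodide of the amino ester (trimethylammonium iodide of 19) | COC(=O)C(C[N+](C)(C)C)C[C@H](C(C)=C)CC(OC)OC.[I-] | intermediate
21 | methyl (4S)-6,6-dimethoxy-2-methylidene-4-(prop-1-en-2-yl)hexanoate | COC(=O)C(=C)C[C@H](C(C)=C)CC(OC)OC | intermediate
22 | hydroxy ester: C9–C10 coupled product with free C20–OH cis to C19 and C7 methyl ester (C8 epimers) | COC(=O)C(C[C@H](C(C)=C)CC(OC)OC)C[C@]1(CO)CCC[C@@]2(C)COC(=O)[C@H]21 | intermediate
23 | spiro bis-lactone acetal: δ-lactone C10–C20–O–C7(=O)–C8–C9 on the cis-fused A-ring γ-lactone, C8 carrying the (2S)-4,4-dimethoxy-2-(prop-1-en-2-yl)butyl chain (C8 epimers) | O=C1OC[C@]2(CCC[C@@]3(C)COC(=O)[C@H]32)CC1C[C@H](C(C)=C)CC(OC)OC | intermediate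
24 | C8 phenylselenide of 23 | O=C1OC[C@]2(CCC[C@@]3(C)COC(=O)[C@H]32)CC1([Se]c1ccccc1)C[C@H](C(C)=C)CC(OC)OC | intermediate
25 | C8=C9 unsaturated spiro bis-lactone acetal | O=C1OC[C@]2(CCC[C@@]3(C)COC(=O)[C@H]32)C=C1C[C@H](C(C)=C)CC(OC)OC | intermediate
26 | C11 aldehyde of the unsaturated spiro bis-lactone (side chain (2S)-4-oxo-2-(prop-1-en-2-yl)butyl) | O=C1OC[C@]2(CCC[C@@]3(C)COC(=O)[C@H]32)C=C1C[C@H](C(C)=C)CC=O | intermediate
27 | tetracyclic 11-alcohol (ring C closed, 11-OH, 13-isopropenyl, C8–H either epimer, both lactones intact) | CC(=C)[C@@H]1C[C@@H](O)[C@H]2[C@@]3(CCC[C@@]4(C)COC(=O)[C@H]43)COC(=O)C2C1 | intermediate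
28 | C15 allylic alcohol: 27 with the C13 substituent as 3-hydroxyprop-1-en-2-yl | OCC(=C)[C@@H]1C[C@@H](O)[C@H]2[C@@]3(CCC[C@@]4(C)COC(=O)[C@H]43)COC(=O)C2C1 | intermediate
29 | tetracyclic enal: 27 with the C13 substituent as 3-oxoprop-1-en-2-yl (C15 = CHO) | O=CC(=C)[C@@H]1C[C@@H](O)[C@H]2[C@@]3(CCC[C@@]4(C)COC(=O)[C@H]43)COC(=O)C2C1 | intermediate
30 | 15-deoxo-15-hydroxyludongnin A (C15 epimers) | C=C1C(O)[C@]23C[C@H]1C[C@@H](O)[C@H]2[C@@]1(CCC[C@@]2(C)COC(=O)[C@H]21)COC3=O | intermediate
31 | ludongnin A | C=C1C(=O)[C@]23C[C@H]1C[C@@H](O)[C@H]2[C@@]1(CCC[C@@]2(C)COC(=O)[C@H]21)COC3=O | target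

**Step count and risks**

Total steps: 18. Longest linear sequence: 13 (steps 1–6, then 12–18); the fragment branch is steps 7–11.

Steps most likely to fail:

1. Step 5. The hemiketal alkoxide may be too sparsely populated, so that the bromo enolate is consumed by intermolecular alkylation before the 1,2-shift occurs, and residual base may move the exocyclic alkene of the product into conjugation with the lactone. The fallback is a photochemical Wolff ring contraction. It sets out from 7: detrifluoroacetylative diazo transfer (LiHMDS, 2,2,2-trifluoroethyl trifluoroacetate; then methanesulfonyl azide, Et3N, H2O) should give (3R)-2-diazo-3-(hydroxymethyl)-3-methyl-7-methylidenecycloheptan-1-one F1. Irradiation (365 nm, dilute THF) expels nitrogen, C10 migrates from C6 to C5, and the vinylketene F2 is trapped by the C19 hydroxyl. The route is rejoined at 11; in this variant the ring junction rests on kinetic α-protonation of the dienol.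

2. Step 12. The tertiary radical may be reduced by a second Ti(III) and lost through β-hydride elimination to allylic alcohols before it adds to the hindered acrylate, or it may add on both faces of C10 if the lactone reacts through its other chair. The fallback replaces the radical by a polar union. It sets out from 12: BF3·OEt2 (Meinwald rearrangement) should give the C10 carbaldehyde F3 (the aldehyde carbon is C20). Its enolate (catalytic KOt-Bu, t-BuOH–THF) adds in Michael fashion to 21 to give the quaternary aldehyde ester F4. NaBH4 reduces the aldehyde to hydroxy ester 22, which lactonises with DBU, and the route is rejoined at 23.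

3. Step 17. The amide base may add to the unhindered aldehyde before it removes the C8 proton, and the aldolate may revert by retro-aldol cleavage, because the bicyclo[3.2.1]octane with its quaternary C8 is strained. The fallback generates the enolate reductively at a C–Br bond (samarium Reformatsky reaction) and so needs no base in the presence of the aldehyde. It sets out from 27: LiHMDS (2.2 equiv) and then CBr4 should give the C8 bromo lactone F5. SeO2/t-BuOOH hydroxylates the isopropenyl methyl group to the bromo allylic alcohol F6, and MnO2 gives the bromo enal F7. SmI2 (THF, −78 °C, inverse addition) reduces the C–Br bond, the samarium enolate adds to the C15 aldehyde, and the route is rejoined at 30.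

Further compounds
F1 | step 5 | (3R)-2-diazo-3-(hydroxymethyl)-3-methyl-7-methylidenecycloheptan-1-one | C=C1CCC[C@@](C)(CO)C(=[N+]=[N-])C1=O
F2 | step 5 | vinylketene: (6R)-6-(hydroxymethyl)-6-methyl-2-methylidenecyclohexylidene ketene | C=C1CCC[C@@](C)(CO)C1=C=O
F3 | step 12 | C10 carbaldehyde of the cis-fused A-ring lactone (C10 epimers) | O=CC1CCC[C@@]2(C)COC(=O)[C@H]21
F4 | step 12 | C10 quaternary aldehyde ester (Michael adduct of F3 and 21, C8 epimers) | COC(=O)C(C[C@H](C(C)=C)CC(OC)OC)C[C@]1(C=O)CCC[C@@]2(C)COC(=O)[C@H]21
F5 | step 17 | C8 bromo lactone of 27 (C8 epimers) | CC(=C)[C@@H]1C[C@@H](O)[C@H]2[C@@]3(CCC[C@@]4(C)COC(=O)[C@H]43)COC(=O)C2(Br)C1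
F6 | step 17 | bromo allylic alcohol (F5 with the C13 substituent as 3-hydroxyprop-1-en-2-yl) | OCC(=C)[C@@H]1C[C@@H](O)[C@H]2[C@@]3(CCC[C@@]4(C)COC(=O)[C@H]43)COC(=O)C2(Br)C1
F7 | step 17 | bromo enal (F5 with the C13 substituent as 3-oxoprop-1-en-2-yl) | O=CC(=C)[C@@H]1C[C@@H](O)[C@H]2[C@@]3(CCC[C@@]4(C)COC(=O)[C@H]43)COC(=O)C2(Br)C1
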